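**Numbering.** Ring A of the target is numbered C1 (CH2OH), C2 (H), C3 (Br), C4 (OH), C5 (OH), C6 (arylmethyl). Ring B is the 3-bromo-4-hydroxyphenyl ring. Compounds carry the numbers 1–16 of the list after the steps.

**Remark on the chemistry.** The target has no stereocentre. The single sp3 centre that appears in 10, 11 and 12 is carried as a racemate and disappears on aromatization.

## Analysis of the target

Compound 16 is a diarylmethane in which ring A, a pentasubstituted benzene, is joined through one methylene group to ring B. Ring A carries CH2OH at C1, bromine at C3, hydroxyls at C4 and C5 and the arylmethyl group at C6, so its only hydrogen is at C2. There are no stereocentres, and the problem is one of regiochemistry around five contiguous substituted carbons. The catechol is easily oxidized to an ortho-quinone. The C1 hydroxymethyl group stands para to the C4 hydroxyl, so it can ionize to a quinone methide under acid, base or heat. The two aryl bromides rule out hydrogenolysis, zerovalent palladium and halogen–metal exchange late in the route. Placing the arylmethyl group at C6 between two substituted carbons, and bromine at C3 only, is hard to do by substitution on a preformed catechol. The route rests on reading ring A as the aromatized form of a 2-alkoxycyclohex-2-enone: C4 is the ketone, C5 the enol ether carbon, C6 the beta carbon, C1 an ester-bearing sp3 carbon and C2–C3 two methylenes. In that ring C3 is the only enolizable ketone alpha carbon, which is where halogenation starts the aromatization and where bromine must end up.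

## Retrosynthetic reasoning

**16 from 15.** The C1 hydroxymethyl group is traced back to the methyl ester of 15; no skeletal bond is cut. The reduction is placed last because the para-hydroxybenzyl alcohol of 16 would not survive Lewis-acid ether cleavage or electrophilic halogenation. The forward step has to deliver hydride to an ester deactivated by three aluminium phenoxides without hydrogenolysing the new benzylic C–O bond.

**15 from 14.** The two O–CH3 bonds are cut, at C5 of ring A and at C4 of ring B. Methyl ethers are the smallest groups that survive enolate, amine and halogenation chemistry, and both fall in one operation. The C4 hydroxyl needs no protection because it is born free from the ketone.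

**14 from 11.** The C3–Br bond and the aromatic unsaturation are removed together. In 11, C3 is the only ketone alpha carbon that carries hydrogen. In phenol 13, C3 is the only open position ortho to the new hydroxyl, and the para position is blocked by the ester. One electrophile can therefore serve as oxidant and as substituent, and the position of the halogen is not a separate problem. The forward sequence is alpha-halogenation to 12, loss of hydrogen halide and tautomerization to 13, then ortho-bromination.

**11 from 4 and 9 (key disconnection).** The C1–C2 bond and the C5=C6 double bond are cut. C1 lies between an ester and the C6 carbonyl, so it is a doubly activated donor, and C2 is the beta carbon of a vinyl ketone. C5 is alpha to the C4 ketone, and C6 is itself a ketone. Both bonds therefore form with natural polarity. Two small acyclic pieces deliver all six ring carbons, both oxygens, the ester and the arylmethyl group. The forward reaction has to add C1 of 4 to 9 and then close the ring from C5 onto C6, not in the competing direction.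

**4 from 1 and 2, through 3.** The bond between the acyl carbon (future C6) and the activated methylene (future C1) is cut. Compound 2 serves as an acetate equivalent that is unmasked by alcoholysis with decarboxylation. Ring B arrives intact from 1 with its bromine and methoxy group already in place, so it never has to be halogenated.

**9 from 7 and 8; 7 from 5 and 6.** The acyl–vinyl bond is cut. The N-methoxy-N-methylamide 7 holds the addition of 8 at the ketone stage.

## Alternatives that were turned down

**Alternative 1: aryne three-component coupling.**
- Disconnection: ring A is kept aromatic throughout. The bonds from C1 and C6 to their exocyclic carbons are formed on aryne A2 with isocyanide A4 and aldehyde A3.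
- Forward key step: A4 adds at the aryne carbon remote from the methoxy group (C1). The aryl anion at C6 adds to A3, and the alkoxide closes on the nitrilium carbon to give iminolactone A1.
- For: it is convergent. The methoxy group next to the aryne bond fixes the regiochemistry, and the bromine and both oxygens are in place before the coupling. On positional certainty it is stronger than the chosen route.
- Against: A2 must be generated from a pentasubstituted benzene whose own preparation needs several regiocontrolled steps. A1 carries one oxygen too many at the diarylmethyl carbon. Imidate hydrolysis, ionic deoxygenation of the benzylic C–O bond in the presence of two aryl bromides, reduction of the carboxyl carbon and cleavage of three methyl ethers must follow.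
- Comparison: the chosen route gives up pre-set regiochemistry. In return it starts from cheap acyclic pieces, has the benzylic carbon at the methylene level from the outset, and is clearly shorter.

**Alternative 2: inverse-demand pyrone cycloaddition.**
- Disconnection: ring A bonds C3–C4 and C5–C6 are formed between bromopyrone A6 and ketene silyl acetal A7.
- Forward key step: the nucleophilic carbon of A7 attacks the pyrone carbon that bears the arylmethyl group. Ring closure, decarboxylative retro-cycloaddition and loss of silanol then give arene A5.
- For: the fully substituted arene forms directly with bromine and both oxygens in place. No oxidation step and no late bromination are needed, and the polarization of both partners fixes the orientation. On these points it is as strong as or stronger than the chosen route.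
- Against: A6 is a fully substituted pyrone that must itself be built, most plausibly from keto ester 4, and then brominated. A ring is thus made only to be destroyed. The first bond forms at a hindered, fully substituted pyrone carbon, and ketene acetals can stop at conjugate addition or ring opening. A5 also carries one more methyl ether to cleave.
- Comparison: the overall step count is similar. The chosen route reaches the ring in one step from 4 with stable reagents and gets the bromine as part of the aromatization.

**Alternative 3: gold-catalysed furan–yne phenol synthesis.**
- Disconnection: ring A bonds C6–C1 and C5–C4 are formed from furan–yne A9.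
- Forward key step: the gold-activated alkyne is attacked by the furan. Through carbene, oxepine and arene oxide intermediates the furan oxygen becomes the C5 hydroxyl of phthalan A8.
- For: the conditions are mild and atom-economic. Bromine comes in with the furan, and reductive opening of the phthalan at its diarylmethyl carbon would reveal CH2Ar and CH2OH in one operation. That end-game is more elegant than an ester reduction.
- Against: A8 has no oxygen at C4. The catechol would have to be completed by a late ortho-oxidation at a position flanked by bromine. A9 needs a brominated furan carbinol and an aryl propargyl alcohol, and the bromine lowers the nucleophilicity of the furan.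
- Comparison: the chosen route carries both oxygens from the start and needs no late C–H oxidation.

Key step: step 5

## Route

Step 1
Reactants: 1 3-bromo-4-methoxyphenylacetic acid; 2 Meldrum's acid (2,2-dimethyl-1,3-dioxane-4,6-dione)
Product: 3 5-[2-(3-bromo-4-methoxyphenyl)-1-hydroxyethylidene]-2,2-dimethyl-1,3-dioxane-4,6-dione
Conditions: DCC (1.1 equiv), DMAP (1.3 equiv), CH2Cl2, 0 °C → rt
Reagents that add atoms: none
Why: Carbodiimide activation of the acid and C-acylation of the acidic methylene of 2 through the acylpyridinium give the stable enol 3; this is the standard Meldrum's acid acylation used to make beta-keto esters.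

Step 2
Reactants: 3 5-[2-(3-bromo-4-methoxyphenyl)-1-hydroxyethylidene]-2,2-dimethyl-1,3-dioxane-4,6-dione
Product: 4 methyl 4-(3-bromo-4-methoxyphenyl)-3-oxobutanoate
Conditions: MeOH, reflux
Reagents that add atoms: methanol, CO
Why: Thermal fragmentation of the acyl Meldrum's acid releases acetone and carbon dioxide and gives an acylketene that methanol traps as the beta-keto ester; the aryl bromide and aryl ether are untouched.

Step 3
Reactants: 5 methoxyacetyl chloride; 6 N,O-dimethylhydroxylamine hydrochloride
Product: 7 N,2-dimethoxy-N-methylacetamide
Conditions: Et3N (2.2 equiv), CH2Cl2, 0 °C → rt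
Reagents that add atoms: none
Why: Simple N-acylation of the free hydroxylamine gives the Weinreb amide.

Step 4
Reactants: 7 N,2-dimethoxy-N-methylacetamide; 8 vinylmagnesium bromide
Product: 9 1-methoxybut-3-en-2-one
Conditions: CH2=CHMgBr (1.2 equiv), THF, −78 → 0 °C; inverse quench into cold 2 M HCl/Et2O; short-path distillation, kept cold with BHT
Reagents that add atoms: none
Why: Weinreb ketone synthesis: the chelated tetrahedral magnesium adduct stops the addition at the ketone stage. The inverse acidic quench protonates the released amine before it can add to the new enone.

Step 5
Reactants: 4 methyl 4-(3-bromo-4-methoxyphenyl)-3-oxobutanoate; 9 1-methoxybut-3-en-2-one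
Product: 11 methyl 2-(3-bromo-4-methoxybenzyl)-3-methoxy-4-oxocyclohex-2-ene-1-carboxylate (racemic), via diketo ester 10 (not isolated)
Conditions: 9 (1.05 equiv, slow addition), Et3N (0.1 equiv), PhMe, 0 °C → rt; then pyrrolidine (0.3 equiv), AcOH (0.3 equiv), 4 Å MS, 50 °C
Reagents that add atoms: none
Why: Triethylamine forms the stabilized enolate of 4 at the doubly activated carbon (future C1), which adds to the unhindered terminus of enone 9 (future C2) and gives diketo ester 10 with the C1–C2 bond; this is the Michael half of a Robinson annulation. Pyrrolidinium acetate then condenses with the only unhindered ketone of 10, the methoxymethyl ketone at C4, and as with other alpha-oxygenated ketones the enamine should form toward the oxygen-bearing carbon C5. This enamine attacks the C6 ketone, which the neighbouring ester activates, in a 6-(enolendo)-exo-trig aldol closure of ring A; loss of water and hydrolysis of the iminium give the tetrasubstituted alkoxy enone 11 with the C5=C6 bond. The closest known reaction is the Hagemann ester synthesis from acetoacetates and vinyl ketones under pyrrolidinium acetate catalysis. The one stereocentre, C1, arises racemic and epimerizable, and no control is needed because aromatization removes it. The selectivity required is closure from C5 onto C6 and not from the benzylic methylene onto the C4 ketone: the branched C6 ketone is slow to form an enamine, the weakly basic medium keeps the benzylic enolate concentration low, and irreversible dehydration to the conjugated enone drains the desired aldol. Slow addition of 9 limits a second Michael addition at C1.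

Step 6
Reactants: 11 methyl 2-(3-bromo-4-methoxybenzyl)-3-methoxy-4-oxocyclohex-2-ene-1-carboxylate
Product: 14 methyl 5-bromo-2-(3-bromo-4-methoxybenzyl)-4-hydroxy-3-methoxybenzoate, via bromo ketone 12 (not isolated), via phenol 13 (not isolated)
Conditions: Br2 (1.0 equiv), AcOH, rt → 60 °C; then Br2 (1.05 equiv), 15 °C
Reagents that add atoms: bromine, BrBr
Why: Acid-catalysed enolization and bromination give bromo ketone 12, which loses HBr to a cyclohexadienone that tautomerizes to phenol 13; bromination at any ring carbon (C1 through the dienol as well as C3) converges on 13. The second equivalent brominates 13 at C3, the only free position ortho to the new hydroxyl, with the para position blocked by the ester; the bromoanisole ring B is far less reactive than the phenol. The reaction type is halogenation–dehydrohalogenation aromatization of a cyclohexenone followed by electrophilic bromination of a phenol.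

Step 7
Reactants: 14 methyl 5-bromo-2-(3-bromo-4-methoxybenzyl)-4-hydroxy-3-methoxybenzoate
Product: 15 methyl 5-bromo-2-(3-bromo-4-hydroxybenzyl)-3,4-dihydroxybenzoate
Conditions: BBr3 (5 equiv), CH2Cl2, −78 → 0 °C; ice-water
Reagents that add atoms: none
Why: Lewis acid-mediated cleavage of both aryl methyl ethers by bromide attack at methyl; the ring A ether is assisted by formation of a cyclic catechol borate. At or below 0 °C the methyl ester, the aryl bromides and the diarylmethane should survive.

Step 8
Reactants: 15 methyl 5-bromo-2-(3-bromo-4-hydroxybenzyl)-3,4-dihydroxybenzoate
Product: 16 6-bromo-3-(3-bromo-4-hydroxybenzyl)-4-(hydroxymethyl)benzene-1,2-diol (CNP0232913.0)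
Conditions: iBu2AlH (8 equiv), THF, −78 → 0 °C; EtOAc, then degassed aq. KNaC4H4O6
Reagents that add atoms: none
Why: Three equivalents of hydride are consumed by the phenols and the excess reduces the ester through the aldehyde to the primary alcohol, a standard ester reduction that leaves aryl bromides alone. Low temperature and a neutral tartrate work-up avoid quinone methide formation from the para-hydroxybenzyl alcohol.

## Compound list

1 | 3-bromo-4-methoxyphenylacetic acid | COc1ccc(CC(=O)O)cc1Br | starting material
2 | Meldrum's acid (2,2-dimethyl-1,3-dioxane-4,6-dione) | CC1(C)OC(=O)CC(=O)O1 | starting material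
3 | 5-[2-(3-bromo-4-methoxyphenyl)-1-hydroxyethylidene]-2,2-dimethyl-1,3-dioxane-4,6-dione | COc1ccc(CC(O)=C2C(=O)OC(C)(C)OC2=O)cc1Br | intermediate
4 | methyl 4-(3-bromo-4-methoxyphenyl)-3-oxobutanoate | COC(=O)CC(=O)Cc1ccc(OC)c(Br)c1 | intermediate
5 | methoxyacetyl chloride | COCC(=O)Cl | starting material
6 | N,O-dimethylhydroxylamine hydrochloride | CNOC.Cl | starting material
7 | N,2-dimethoxy-N-methylacetamide | COCC(=O)N(C)OC | intermediate
8 | vinylmagnesium bromide | C=C[Mg]Br | starting material
9 | 1-methoxybut-3-en-2-one | COCC(=O)C=C | intermediate
10 | methyl 2-[2-(3-bromo-4-methoxyphenyl)acetyl]-6-methoxy-5-oxohexanoate (racemic; not isolated) | COC(=O)C(CCC(=O)COC)C(=O)Cc1ccc(OC)c(Br)c1 | intermediate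
11 | methyl 2-(3-bromo-4-methoxybenzyl)-3-methoxy-4-oxocyclohex-2-ene-1-carboxylate (racemic) | COC(=O)C1CCC(=O)C(OC)=C1Cc1ccc(OC)c(Br)c1 | intermediate
12 | methyl 5-bromo-2-(3-bromo-4-methoxybenzyl)-3-methoxy-4-oxocyclohex-2-ene-1-carboxylate (racemic mixture of diastereomers; not isolated) | COC(=O)C1CC(Br)C(=O)C(OC)=C1Cc1ccc(OC)c(Br)c1 | intermediate
13 | methyl 2-(3-bromo-4-methoxybenzyl)-4-hydroxy-3-methoxybenzoate (not isolated) | COC(=O)c1ccc(O)c(OC)c1Cc1ccc(OC)c(Br)c1 | intermediate
14 | methyl 5-bromo-2-(3-bromo-4-methoxybenzyl)-4-hydroxy-3-methoxybenzoate | COC(=O)c1cc(Br)c(O)c(OC)c1Cc1ccc(OC)c(Br)c1 | intermediate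
15 | methyl 5-bromo-2-(3-bromo-4-hydroxybenzyl)-3,4-dihydroxybenzoate | COC(=O)c1cc(Br)c(O)c(O)c1Cc1ccc(O)c(Br)c1 | intermediate
16 | 6-bromo-3-(3-bromo-4-hydroxybenzyl)-4-(hydroxymethyl)benzene-1,2-diol (CNP0232913.0) | OCc1cc(Br)c(O)c(O)c1Cc1ccc(O)c(Br)c1 | target

## Step count and risk

Total step count: 8. Longest linear sequence: 6 steps (steps 1, 2, 5, 6, 7, 8; the branch through steps 3 and 4 is equally long).

**Step 5 (key step).**
- Risk: the ring may close in the wrong direction. The benzylic methylene of 10 is acidified by the aryl ring, and the C4 ketone is activated by its methoxy group, so attack of the benzylic carbon on C4 is equally allowed as a 6-(enolendo)-exo-trig closure. A second Michael addition at C1 and pyran formation from the 1,5-dicarbonyl unit are lesser risks.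
- Fallback: it sets out from 4 and replaces the aldol by an olefination that can only join C5 to C6. Michael addition of 4 to methyl acrylate (K2CO3, MeCN) should give dimethyl 2-[2-(3-bromo-4-methoxyphenyl)acetyl]pentanedioate F1. Its keto ester unit is turned into the sodium enolate (NaH, THF), which shields that ketone and ester. Lithiated diethyl (methoxymethyl)phosphonate (LiN(iPr)2, THF, −78 °C) then acylates at the remaining ester to give methyl 2-[2-(3-bromo-4-methoxyphenyl)acetyl]-6-(diethoxyphosphoryl)-6-methoxy-5-oxohexanoate F2. Intramolecular Horner–Wadsworth–Emmons olefination (LiCl, iPr2NEt, MeCN) comes back to the route at 11.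

**Step 6.**
- Risk: bromine is used as oxidant and as substituent in one flask. Bromination of ring B ortho to its methoxy group, bromination of the diarylmethane carbon, or HBr-induced cleavage of the enol ether before aromatization would erode the material.
- Fallback: it separates oxidation from halogenation and sets out from 11. Soft enolization (TMSOTf, Et3N, CH2Cl2, 0 °C) should give the ester-conjugated silyl dienol ether methyl 2-(3-bromo-4-methoxybenzyl)-3-methoxy-4-(trimethylsilyloxy)cyclohexa-1,3-diene-1-carboxylate F3. DDQ (1.1 equiv, CH2Cl2, 0 °C) dehydrogenates this cyclohexa-1,3-diene to aryl silyl ether methyl 2-(3-bromo-4-methoxybenzyl)-3-methoxy-4-(trimethylsilyloxy)benzoate F4. Dilute HCl in MeOH frees phenol 13, now isolated. One equivalent of N-bromosuccinimide in MeCN at 0 °C then brominates C3 and rejoins the route at 14.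

**Step 8.**
- Risk: the reduction may stall because the aluminium phenoxide para to the ester donates into the carbonyl and the polyaluminate may precipitate. If forced, the para-oxido benzylic alkoxide can ionize to a quinone methide and be reduced further to a methyl group. The catechol can also oxidize during work-up.
- Fallback: it sets out from 15. Silylation (TBSCl, imidazole, DMF) gives methyl 5-bromo-2-[3-bromo-4-(tert-butyldimethylsilyloxy)benzyl]-3,4-bis(tert-butyldimethylsilyloxy)benzoate F5. iBu2AlH (2.5 equiv, CH2Cl2, −78 °C) reduces this ordinary ester to {5-bromo-2-[3-bromo-4-(tert-butyldimethylsilyloxy)benzyl]-3,4-bis(tert-butyldimethylsilyloxy)phenyl}methanol F6. Buffered fluoride (Et3N·3HF, THF, rt) removes the silyl groups and arrives at 16.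

**Step 4.**
- Risk: on quenching, the liberated N,O-dimethylhydroxylamine may add in conjugate fashion to the vinyl ketone. The small enone may also polymerize or be lost by evaporation during isolation.
- Fallback: it turns the side reaction into a latent enone and sets out from 7 and 8. After the Grignard addition the mixture is quenched with aqueous NH4Cl at 0 °C and stirred, so that the released amine adds to the enone and gives the non-volatile 1-methoxy-4-[methoxy(methyl)amino]butan-2-one F7. In step 5, F7 is used with DBU (1.1 equiv) in place of Et3N and 9. Retro-aza-Michael elimination releases 9 in the flask in the presence of 4, as in the Mannich-base variant of the Robinson annulation, and the route is rejoined at 9.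

## Further compounds

F1 | step 5 | dimethyl 2-[2-(3-bromo-4-methoxyphenyl)acetyl]pentanedioate (racemic) | COC(=O)CCC(C(=O)OC)C(=O)Cc1ccc(OC)c(Br)c1
F2 | step 5 | methyl 2-[2-(3-bromo-4-methoxyphenyl)acetyl]-6-(diethoxyphosphoryl)-6-methoxy-5-oxohexanoate (mixture of diastereomers) | CCOP(=O)(OCC)C(OC)C(=O)CCC(C(=O)OC)C(=O)Cc1ccc(OC)c(Br)c1
F3 | step 6 | methyl 2-(3-bromo-4-methoxybenzyl)-3-methoxy-4-(trimethylsilyloxy)cyclohexa-1,3-diene-1-carboxylate | COC(=O)C1=C(Cc2ccc(OC)c(Br)c2)C(OC)=C(O[Si](C)(C)C)CC1
F4 | step 6 | methyl 2-(3-bromo-4-methoxybenzyl)-3-methoxy-4-(trimethylsilyloxy)benzoate | COC(=O)c1ccc(O[Si](C)(C)C)c(OC)c1Cc1ccc(OC)c(Br)c1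
F5 | step 8 | methyl 5-bromo-2-[3-bromo-4-(tert-butyldimethylsilyloxy)benzyl]-3,4-bis(tert-butyldimethylsilyloxy)benzoate | COC(=O)c1cc(Br)c(O[Si](C)(C)C(C)(C)C)c(O[Si](C)(C)C(C)(C)C)c1Cc1ccc(O[Si](C)(C)C(C)(C)C)c(Br)c1
F6 | step 8 | {5-bromo-2-[3-bromo-4-(tert-butyldimethylsilyloxy)benzyl]-3,4-bis(tert-butyldimethylsilyloxy)phenyl}methanol | OCc1cc(Br)c(O[Si](C)(C)C(C)(C)C)c(O[Si](C)(C)C(C)(C)C)c1Cc1ccc(O[Si](C)(C)C(C)(C)C)c(Br)c1
F7 | step 4 | 1-methoxy-4-[methoxy(methyl)amino]butan-2-one | COCC(=O)CCN(C)OC
A1 | alternative 1 | (1Z)-5-bromo-3-(3-bromo-4-methoxyphenyl)-N-tert-butyl-6,7-dimethoxy-3H-isobenzofuran-1-imine (racemic) | CC(C)(C)/N=C1\OC(c2ccc(OC)c(Br)c2)c2c1cc(Br)c(OC)c2OC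
A2 | alternative 1 | 5-bromo-3,4-dimethoxybenzyne | COC1=C(OC)C(Br)=CC#C1
A3 | alternative 1 | 3-bromo-4-methoxybenzaldehyde | COc1ccc(C=O)cc1Br
A4 | alternative 1 | tert-butyl isocyanide | CC(C)(C)[N+]#[C-]
A5 | alternative 2 | methyl 5-bromo-2-(3-bromo-4-methoxybenzyl)-3,4-dimethoxybenzoate | COC(=O)c1cc(Br)c(OC)c(OC)c1Cc1ccc(OC)c(Br)c1
A6 | alternative 2 | methyl 3-bromo-6-(3-bromo-4-methoxybenzyl)-2-oxo-2H-pyran-5-carboxylate | COC(=O)C1=C(Cc2ccc(OC)c(Br)c2)OC(=O)C(Br)=C1
A7 | alternative 2 | (1,2-dimethoxyethenyloxy)trimethylsilane | COC=C(OC)O[Si](C)(C)C
A8 | alternative 3 | 6-bromo-3-[3-bromo-4-(tert-butyldimethylsilyloxy)phenyl]-1,3-dihydroisobenzofuran-4-ol (racemic) | Oc1cc(Br)cc2c1C(c1ccc(O[Si](C)(C)C(C)(C)C)c(Br)c1)OC2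
A9 | alternative 3 | 4-bromo-2-({1-[3-bromo-4-(tert-butyldimethylsilyloxy)phenyl]prop-2-yn-1-yloxy}methyl)furan (racemic) | C#CC(OCc1cc(Br)co1)c1ccc(O[Si](C)(C)C(C)(C)C)c(Br)c1
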